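Remark: the ring atoms of the target are numbered as in 2,3-dihydro-1,4-benzodioxine (O1, C2, C3, O4, C4a, C5–C8, C8a), and the SMILES is read as the (2S,3S)-trans isomer. Compounds 1, 3 and 6 are taken as purchased.

## Analysis of the target

Target 14 is a 2,3-dihydro-1,4-benzodioxine neolignan. Ring C (O1, C2, C3, O4, C4a, C8a) is fused to ring B (C4a–C8a), which carries a methoxy group at C5 and an (E)-3-hydroxyprop-1-enyl chain at C7. C2 carries ring A (4-hydroxy-3,5-dimethoxyphenyl) and C3 carries a hydroxymethyl group. The only stereocentres are C2 (S) and C3 (S); they are adjacent and trans, with ring A and the CH2OH group on opposite faces of ring C, both pseudo-equatorial.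

The two oxygens of ring B are not equivalent. O4 (bonded to C3) sits on C4a, next to the C5 methoxy group and para to the C7 chain. O1 (bonded to C2) sits on C8a, meta to the chain. Any synthesis must therefore decide which oxygen of ring B meets which carbon.

The sensitive groups are:
- the C2–O1 bond, a p-hydroxybenzyl aryl ether that ionises to a p-quinone methide, so C2 is stereolabile while C3 is not;
- the allylic alcohol on an electron-rich styrene (acid- and oxidant-sensitive, E geometry must be kept);
- two electron-rich arenes and a free phenol, which rule out hydrogenolysis and harsh oxidants.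

The feature the route is built on is this. C2 is the benzylic carbon para to the free C4'–OH of ring A, and both ortho positions of that phenol (C3', C5') are blocked by methoxy groups. A phenoxyl radical on ring A can therefore only end as the p-quinone methide at C2. The phenolic O1 on C8a is placed to add to C2 in a 6-exo closure of ring C. The real difficulty is then reduced to the absolute configuration at C3 and the regiochemistry on ring B.

## Retrosynthetic reasoning

**14 from 13.** The allylic alcohol is the most acid- and oxidant-sensitive group, so it is unveiled last, by hydride reduction of the methyl (E)-acrylate in 13. Carrying the chain as the ester also keeps ring B less electron-rich during the oxidative step.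

**13 from 11 through 12 (key disconnection).** The C2–O1 bond is cut and, in the same retrosynthetic move, the oxygen at C2 is removed altogether: C2 becomes a plain benzylic CH2 in phenol 11. Forward, a two-electron oxidation of the ring-A phenol gives quinone methide 12, and the C8a hydroxyl adds to C2. This bond is chosen because it is the only bond of ring C whose carbon is made electrophilic by the target's own substitution (the para C4'–OH). The gain is that 11 has one stereocentre instead of two, no benzylic alcohol to protect or differentiate, and no ring. The forward step must oxidise the ring-A phenol in the presence of the ring-B phenol, close ring C, and set C2 trans to C3.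

**11 from 10 from 9.** The CH2OH group on the future C3 is carried as a methyl ester in 9 because the ester activates that carbon for a clean SN2 ether formation. It is reduced before the key step: an ester next to a quinone methide would make the C3–H acidic and allow tautomerisation to an achiral enol ether. The silyl group on ring A is removed just before the oxidation (10 to 11).

**9 from 5 and 7 through 8.** The O4–C3 bond is cut. Forward, the hydroxyl of lactate 5 is turned into triflate 8 and displaced with inversion by the phenoxide of 7. The regiochemistry on ring B comes from acidity: the hydroxyl of 7 para to the acrylate is the more acidic one, and it becomes O4. The other hydroxyl stays free and becomes O1.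

**5 from 2 (through 4) and 3.** The C2–C1' bond (benzylic carbon to ring A) is cut. Forward, aryl Grignard reagent 4 opens the chiral-pool epoxide 3 at its CH2 carbon. The stereocentre of 3 is not touched and becomes C3 of the target, the epoxide CH2 becomes C2, and the ester carbon becomes the CH2OH carbon.

**7 from 6, and 2 from 1.** A Wittig olefination installs the E-acrylate on 6; silylation of 1 makes the aryl bromide fit for Grignard formation.

## Alternatives that were turned down

Alternative 1: the textbook polar route with the C2 oxygen in place from the start. The disconnections are O4–C3 by SN2 and C2–O1 by acid-mediated closure of a benzylic alcohol. Forward, asymmetric dihydroxylation (K2OsO2(OH)4, (DHQD)2PHAL) of the silylated ring-A cinnamate gives diol A1. Its α-hydroxyl is activated and displaced by the phenoxide of 7 to give A2, which is reduced, desilylated and cyclised with acid. It was turned down for three reasons. Both hydroxyls of A1 are secondary, and under the basic phenoxide conditions the free β-hydroxyl can close to a glycidate that reopens at the benzylic carbon, giving the wrong ether unless protection steps are added. The benzylic configuration set by the catalyst is erased in the acid closure. A p-oxybenzylic alcohol β to an ester (retro-aldol, elimination) is carried through several basic steps. The route is longer than the one chosen.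

Alternative 2: the biomimetic route, cutting O4–C3 and O1–C2 at once. Forward, Ag2CO3 oxidises a mixture of sinapyl alcohol A3 and 5-hydroxyconiferyl alcohol A4; radical cross-coupling and internal trapping of the quinone methide give the trans-benzodioxane in one step. It was turned down because every intermediate (phenoxyl radicals, o-quinone, quinone methide) is achiral or racemic and unbound to any chiral reagent, so 14 would form together with its enantiomer A5 in equal amounts. A3 also homo-couples, and the side chain of A4 can couple at its own β-carbon. A resolution at the last step would cost at least half of the material.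

Alternative 3: a stereoconvergent reduction followed by closure at the arene. Racemic α-aryloxy-β-keto ester A6 is made from a brominated ring-B phenol. Asymmetric transfer hydrogenation with dynamic kinetic resolution (RuCl(p-cymene)[(R,R)-TsDPEN], HCO2H/Et3N) is expected to give the syn hydroxy ester A7 with both centres set. Ring C is then closed at C8a–O1 by an intramolecular aryl etherification (Pd(OAc)2, bulky biarylphosphine, Cs2CO3) with retention. It was turned down because A7 and the cyclised ester both have an acidic C3–H next to a β-oxygen: under the base of the coupling, retro-aldol of A7 and E1cB ring opening and reclosure of the product through an achiral cinnamate threaten both centres. Avoiding this needs reduction and protection before the coupling, and A6 itself takes four steps. The catalyst control at C2 is also redundant, since the para C4'–OH lets C2 be set from C3.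

Key step: step 7

## Route

Step 1
Reactants: 1 4-bromo-2,6-dimethoxyphenol
Product: 2 tert-butyl(4-bromo-2,6-dimethoxyphenoxy)dimethylsilane
Conditions: TBSCl, imidazole, DMF, rt
Reagents that add atoms: tert-butyldimethylsilyl chloride, CC(C)(C)[Si](C)(C)Cl
Why: Standard silylation of a phenol; the silyl ether masks the acidic hydroxyl for Grignard formation and is later removed by fluoride without touching esters.

Step 2
Reactants: 2 tert-butyl(4-bromo-2,6-dimethoxyphenoxy)dimethylsilane; 3 methyl (2S)-oxirane-2-carboxylate
Product: 5 methyl (2S)-3-[4-(tert-butyldimethylsilyloxy)-3,5-dimethoxyphenyl]-2-hydroxypropanoate, via arylmagnesium bromide 4 (not isolated)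
Conditions: Mg, THF, 45 °C; then CuI (10 mol %), 3, THF, −40 → −20 °C; aq. NH4Cl
Reagents that add atoms: none
Why: Copper-catalysed Grignard opening of a glycidic ester at its unsubstituted CH2 carbon, a known entry to 3-aryl lactates; at low temperature the epoxide reacts before the ester, and the stereocentre of 3 is not touched, so 5 keeps the S configuration.

Step 3
Reactants: 6 3,4-dihydroxy-5-methoxybenzaldehyde
Product: 7 methyl (E)-3-(3,4-dihydroxy-5-methoxyphenyl)prop-2-enoate
Conditions: Ph3P=CHCO2Me, toluene, 90 °C
Reagents that add atoms: methyl (triphenylphosphoranylidene)acetate, COC(=O)C=P(c1ccccc1)(c1ccccc1)c1ccccc1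
Why: Wittig olefination with a stabilised ylide, which tolerates free phenols and gives the E-acrylate.

Step 4
Reactants: 5 methyl (2S)-3-[4-(tert-butyldimethylsilyloxy)-3,5-dimethoxyphenyl]-2-hydroxypropanoate; 7 methyl (E)-3-(3,4-dihydroxy-5-methoxyphenyl)prop-2-enoate
Product: 9 methyl (2R)-3-[4-(tert-butyldimethylsilyloxy)-3,5-dimethoxyphenyl]-2-{2-hydroxy-6-methoxy-4-[(E)-3-methoxy-3-oxoprop-1-enyl]phenoxy}propanoate, via triflate 8 (not isolated)
Conditions: Tf2O, 2,6-lutidine, CH2Cl2, −78 °C; then 7 (1.3 equiv) premixed with K2CO3 (1.3 equiv), MeCN, −20 → 0 °C; AcOH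
Reagents that add atoms: none
Why: SN2 displacement of an α-triflyloxy ester by a phenoxide, which runs fast and with clean inversion (S in 8 to R in 9) because the ester suppresses ionisation and aryl participation; the phenoxide forms at the more acidic hydroxyl of 7 (para to the acrylate), which fixes O4 on the carbon next to the methoxy group.

Step 5
Reactants: 9 methyl (2R)-3-[4-(tert-butyldimethylsilyloxy)-3,5-dimethoxyphenyl]-2-{2-hydroxy-6-methoxy-4-[(E)-3-methoxy-3-oxoprop-1-enyl]phenoxy}propanoate
Product: 10 methyl (E)-3-[4-({(2R)-1-[4-(tert-butyldimethylsilyloxy)-3,5-dimethoxyphenyl]-3-hydroxypropan-2-yl}oxy)-3-hydroxy-5-methoxyphenyl]prop-2-enoate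
Conditions: NaBH4, THF/MeOH, 0 °C → rt
Reagents that add atoms: none
Why: Chemoselective borohydride reduction: the α-aryloxy ester (or the six-membered lactone it may form with the neighbouring ring-B hydroxyl) is activated and is reduced, while the conjugated acrylate is inert under these conditions; the stereocentre is not involved.

Step 6
Reactants: 10 methyl (E)-3-[4-({(2R)-1-[4-(tert-butyldimethylsilyloxy)-3,5-dimethoxyphenyl]-3-hydroxypropan-2-yl}oxy)-3-hydroxy-5-methoxyphenyl]prop-2-enoate
Product: 11 methyl (E)-3-[3-hydroxy-4-({(2R)-1-hydroxy-3-(4-hydroxy-3,5-dimethoxyphenyl)propan-2-yl}oxy)-5-methoxyphenyl]prop-2-enoate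
Conditions: Bu4NF, AcOH, THF, 0 °C
Reagents that add atoms: none
Why: Buffered fluoride cleavage of an aryl silyl ether, which leaves the ester and the alkene alone and frees the ring-A phenol needed for the oxidation.

Step 7
Reactants: 11 methyl (E)-3-[3-hydroxy-4-({(2R)-1-hydroxy-3-(4-hydroxy-3,5-dimethoxyphenyl)propan-2-yl}oxy)-5-methoxyphenyl]prop-2-enoate
Product: 13 methyl (E)-3-[(2S,3S)-2-(4-hydroxy-3,5-dimethoxyphenyl)-3-(hydroxymethyl)-5-methoxy-2,3-dihydro-1,4-benzodioxin-7-yl]prop-2-enoate, via quinone methide 12 (not isolated)
Conditions: Ag2O (1.2 equiv), 4 Å molecular sieves, CH2Cl2, rt, dark; filter; then CSA (5 mol %), CH2Cl2, 0 °C → rt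
Reagents that add atoms: none
Why: Ag2O oxidises the ring-A phenol to its phenoxyl radical, and since both ortho positions carry methoxy groups the radical can only go on, by disproportionation or a second oxidation, to p-quinone methide 12, in which the former benzylic CH2 is an electrophilic sp2 carbon. The closest known reaction types are the Ag2O oxidation of 4-alkyl-2,6-dimethoxyphenols to p-quinone methides and the internal trapping of β-aryloxy quinone methides by an ortho phenol, which gives trans-benzodioxanes in oxidative phenol couplings. The ring-B hydroxyl on the future C8a adds to the exocyclic carbon of 12 (1,6-addition), which re-aromatises ring A and closes ring C in 6-exo-trig mode. The new stereocentre C2 is controlled by C3: in the chair-like transition state the CH2OH group and ring A both take pseudo-equatorial positions, which leads to the trans (2S,3S) isomer. The product is also the thermodynamic isomer, because under catalytic CSA the C2–O1 bond can reopen through the same quinone methide, so any cis material is funnelled to trans while C3, which has no acidic hydrogen at this oxidation level, stays fixed. The step needs oxidation of the ring-A phenol and not of the ring-B phenol; this is secured by the two ortho methoxy groups and the para alkyl group of ring A, whereas the ring-B phenol is hydrogen-bonded to O4, has no para substituent and sits on a ring that carries the acrylate. Over-oxidation of 13 at C2 is limited by the stoichiometry of Ag2O and by the hindered, ring-bound position of the C2–H.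

Step 8
Reactants: 13 methyl (E)-3-[(2S,3S)-2-(4-hydroxy-3,5-dimethoxyphenyl)-3-(hydroxymethyl)-5-methoxy-2,3-dihydro-1,4-benzodioxin-7-yl]prop-2-enoate
Product: 14 4-[(2S,3S)-3-(hydroxymethyl)-7-[(E)-3-hydroxyprop-1-enyl]-5-methoxy-2,3-dihydro-1,4-benzodioxin-2-yl]-2,6-dimethoxyphenol
Conditions: i-Bu2AlH (6 equiv), CH2Cl2, −78 → −40 °C; aq. potassium sodium tartrate
Reagents that add atoms: none
Why: 1,2-Reduction of a cinnamate ester to the E-allylic alcohol with an aluminium hydride, the standard access to cinnamyl alcohols; the free phenol and the primary alcohol only consume extra hydride, and the cold, non-acidic work-up leaves C2–O1 intact.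

## Compound list

1 | 4-bromo-2,6-dimethoxyphenol | COc1cc(Br)cc(OC)c1O | starting material
2 | tert-butyl(4-bromo-2,6-dimethoxyphenoxy)dimethylsilane | COc1cc(Br)cc(OC)c1O[Si](C)(C)C(C)(C)C | intermediate
3 | methyl (2S)-oxirane-2-carboxylate | COC(=O)[C@@H]1CO1 | starting material
4 | [4-(tert-butyldimethylsilyloxy)-3,5-dimethoxyphenyl]magnesium bromide | COc1cc([Mg]Br)cc(OC)c1O[Si](C)(C)C(C)(C)C | intermediate (not isolated)
5 | methyl (2S)-3-[4-(tert-butyldimethylsilyloxy)-3,5-dimethoxyphenyl]-2-hydroxypropanoate | COC(=O)[C@@H](O)Cc1cc(OC)c(O[Si](C)(C)C(C)(C)C)c(OC)c1 | intermediate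
6 | 3,4-dihydroxy-5-methoxybenzaldehyde | COc1cc(C=O)cc(O)c1O | starting material
7 | methyl (E)-3-(3,4-dihydroxy-5-methoxyphenyl)prop-2-enoate | COC(=O)/C=C/c1cc(O)c(O)c(OC)c1 | intermediate
8 | methyl (2S)-3-[4-(tert-butyldimethylsilyloxy)-3,5-dimethoxyphenyl]-2-(trifluoromethylsulfonyloxy)propanoate | COC(=O)[C@@H](OS(=O)(=O)C(F)(F)F)Cc1cc(OC)c(O[Si](C)(C)C(C)(C)C)c(OC)c1 | intermediate (not isolated)
9 | methyl (2R)-3-[4-(tert-butyldimethylsilyloxy)-3,5-dimethoxyphenyl]-2-{2-hydroxy-6-methoxy-4-[(E)-3-methoxy-3-oxoprop-1-enyl]phenoxy}propanoate | COC(=O)[C@H](Oc1c(O)cc(/C=C/C(=O)OC)cc1OC)Cc1cc(OC)c(O[Si](C)(C)C(C)(C)C)c(OC)c1 | intermediate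
10 | methyl (E)-3-[4-({(2R)-1-[4-(tert-butyldimethylsilyloxy)-3,5-dimethoxyphenyl]-3-hydroxypropan-2-yl}oxy)-3-hydroxy-5-methoxyphenyl]prop-2-enoate | OC[C@H](Oc1c(O)cc(/C=C/C(=O)OC)cc1OC)Cc1cc(OC)c(O[Si](C)(C)C(C)(C)C)c(OC)c1 | intermediate
11 | methyl (E)-3-[3-hydroxy-4-({(2R)-1-hydroxy-3-(4-hydroxy-3,5-dimethoxyphenyl)propan-2-yl}oxy)-5-methoxyphenyl]prop-2-enoate | OC[C@H](Oc1c(O)cc(/C=C/C(=O)OC)cc1OC)Cc1cc(OC)c(O)c(OC)c1 | intermediate
12 | methyl (E)-3-[4-({(2R)-1-(3,5-dimethoxy-4-oxocyclohexa-2,5-dien-1-ylidene)-3-hydroxypropan-2-yl}oxy)-3-hydroxy-5-methoxyphenyl]prop-2-enoate | OC[C@H](Oc1c(O)cc(/C=C/C(=O)OC)cc1OC)C=C1C=C(OC)C(=O)C(OC)=C1 | intermediate (not isolated)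
13 | methyl (E)-3-[(2S,3S)-2-(4-hydroxy-3,5-dimethoxyphenyl)-3-(hydroxymethyl)-5-methoxy-2,3-dihydro-1,4-benzodioxin-7-yl]prop-2-enoate | COc1cc([C@@H]2Oc3cc(/C=C/C(=O)OC)cc(OC)c3O[C@H]2CO)cc(OC)c1O | intermediate
14 | 4-[(2S,3S)-3-(hydroxymethyl)-7-[(E)-3-hydroxyprop-1-enyl]-5-methoxy-2,3-dihydro-1,4-benzodioxin-2-yl]-2,6-dimethoxyphenol | COc1cc([C@@H]2Oc3cc(/C=C/CO)cc(OC)c3O[C@H]2CO)cc(OC)c1O | target

## Step count and least certain steps

Total: 8 steps. Longest linear sequence: 7 steps (1, 2, 4, 5, 6, 7, 8); step 3 is a one-step side branch.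

**Step 7 (key step).** Three processes may interfere:
- competing oxidation of the ring-B phenol, followed by intermolecular phenol coupling;
- base-promoted tautomerisation of quinone methide 12 to an enol ether on the Ag2O surface, which would destroy the C3 stereocentre;
- a second oxidation of the product at C2.

The same two-electron oxidation could also be driven at a carbon anode, but that changes only the conditions. The fallback separates the oxidation from the ring closure and removes the second phenol from the oxidation. It sets out from 10 and returns at 13.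
- Both free hydroxyls of 10 are acetylated (Ac2O, pyridine) to give the diacetate F1.
- Buffered fluoride gives the ring-A phenol F2, the only phenol left in the molecule.
- Ag2O converts F2 into the isolable quinone methide F3, which is quenched with methanol.
- K2CO3 in methanol removes the acetates to give the benzylic methyl ether F4 as a mixture of C1 epimers.
- Catalytic CSA in CH2Cl2 ionises the benzylic ether and closes ring C in the conventional acid-mediated way, under thermodynamic control, to 13.

**Step 4.** The risks are alkylation at the less acidic hydroxyl of 7 (loss of regiocontrol), E2 elimination of the triflate towards the cinnamate, and partial epimerisation at the α-carbon if the product lactonises onto the neighbouring phenol under base. The fallback makes the regiochemistry structural. It sets out from 5 (through triflate 8) and returns at 9.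
- The bromophenol methyl (E)-3-(3-bromo-4-hydroxy-5-methoxyphenyl)prop-2-enoate F5 (Wittig product of commercial 5-bromovanillin) has a single hydroxyl and displaces triflate 8 to give the bromo ether F6.
- Miyaura borylation (B2pin2, PdCl2(dppf), KOAc, dioxane, 85 °C) gives the pinacol boronate F7.
- Oxidation with NaBO3·4H2O in THF/water installs the ring-B hydroxyl and gives 9.

**Step 5.** The risks are incomplete discrimination between the two esters (conjugate reduction or reduction of the acrylate) and slow reduction of the hindered α-aryloxy ester; premature loss of the silyl group would be harmless. The fallback avoids an ester at this carbon altogether. It sets out from 4 and returns at 11.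
- Grignard reagent 4 opens commercial (S)-tert-butyldimethylsilyl glycidyl ether under CuI catalysis to give the secondary alcohol F8.
- Its triflate is displaced at low temperature by the phenoxide of 7, with inversion, to give the bis-silyl ether F9.
- Excess buffered Bu4NF removes both silyl groups and gives 11.

This path is one step shorter but puts the ether formation on an unactivated secondary carbon next to an electron-rich benzyl group, which is why it is not the main route.

**Step 8.** The risk is reductive opening of ring C: the aluminium phenoxide of ring A can expel O1 to a quinone methide, which then captures hydride; over-reduction of the alkene is a lesser risk. The fallback reduces before ring C exists. It sets out from 9 and returns at 14.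
- i-Bu2AlH reduces both esters of 9 to give the silylated allylic alcohol F10.
- Buffered fluoride gives the free phenol F11.
- The Ag2O/CSA cyclisation of step 7 is run as the last step and gives 14 directly.

## Further compounds

F1 | step 7 | methyl (E)-3-[3-(acetyloxy)-4-({(2R)-1-(acetyloxy)-3-[4-(tert-butyldimethylsilyloxy)-3,5-dimethoxyphenyl]propan-2-yl}oxy)-5-methoxyphenyl]prop-2-enoate | CC(=O)OC[C@H](Oc1c(OC(C)=O)cc(/C=C/C(=O)OC)cc1OC)Cc1cc(OC)c(O[Si](C)(C)C(C)(C)C)c(OC)c1
F2 | step 7 | methyl (E)-3-[3-(acetyloxy)-4-({(2R)-1-(acetyloxy)-3-(4-hydroxy-3,5-dimethoxyphenyl)propan-2-yl}oxy)-5-methoxyphenyl]prop-2-enoate | CC(=O)OC[C@H](Oc1c(OC(C)=O)cc(/C=C/C(=O)OC)cc1OC)Cc1cc(OC)c(O)c(OC)c1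
F3 | step 7 | methyl (E)-3-[3-(acetyloxy)-4-({(2R)-1-(acetyloxy)-3-(3,5-dimethoxy-4-oxocyclohexa-2,5-dien-1-ylidene)propan-2-yl}oxy)-5-methoxyphenyl]prop-2-enoate | CC(=O)OC[C@H](Oc1c(OC(C)=O)cc(/C=C/C(=O)OC)cc1OC)C=C1C=C(OC)C(=O)C(OC)=C1
F4 | step 7 | methyl (E)-3-[3-hydroxy-4-({(1RS,2S)-3-hydroxy-1-(4-hydroxy-3,5-dimethoxyphenyl)-1-methoxypropan-2-yl}oxy)-5-methoxyphenyl]prop-2-enoate | OC[C@H](Oc1c(O)cc(/C=C/C(=O)OC)cc1OC)C(OC)c1cc(OC)c(O)c(OC)c1
F5 | step 4 | methyl (E)-3-(3-bromo-4-hydroxy-5-methoxyphenyl)prop-2-enoate | COC(=O)/C=C/c1cc(Br)c(O)c(OC)c1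
F6 | step 4 | methyl (2R)-2-{2-bromo-6-methoxy-4-[(E)-3-methoxy-3-oxoprop-1-enyl]phenoxy}-3-[4-(tert-butyldimethylsilyloxy)-3,5-dimethoxyphenyl]propanoate | COC(=O)[C@H](Oc1c(Br)cc(/C=C/C(=O)OC)cc1OC)Cc1cc(OC)c(O[Si](C)(C)C(C)(C)C)c(OC)c1
F7 | step 4 | methyl (2R)-3-[4-(tert-butyldimethylsilyloxy)-3,5-dimethoxyphenyl]-2-{2-methoxy-4-[(E)-3-methoxy-3-oxoprop-1-enyl]-6-(4,4,5,5-tetramethyl-1,3,2-dioxaborolan-2-yl)phenoxy}propanoate | COC(=O)[C@H](Oc1c(B2OC(C)(C)C(C)(C)O2)cc(/C=C/C(=O)OC)cc1OC)Cc1cc(OC)c(O[Si](C)(C)C(C)(C)C)c(OC)c1
F8 | step 5 | (2S)-1-(tert-butyldimethylsilyloxy)-3-[4-(tert-butyldimethylsilyloxy)-3,5-dimethoxyphenyl]propan-2-ol | CC(C)(C)[Si](C)(C)OC[C@@H](O)Cc1cc(OC)c(O[Si](C)(C)C(C)(C)C)c(OC)c1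
F9 | step 5 | methyl (E)-3-[4-({(2R)-1-(tert-butyldimethylsilyloxy)-3-[4-(tert-butyldimethylsilyloxy)-3,5-dimethoxyphenyl]propan-2-yl}oxy)-3-hydroxy-5-methoxyphenyl]prop-2-enoate | CC(C)(C)[Si](C)(C)OC[C@H](Oc1c(O)cc(/C=C/C(=O)OC)cc1OC)Cc1cc(OC)c(O[Si](C)(C)C(C)(C)C)c(OC)c1
F10 | step 8 | (2R)-3-[4-(tert-butyldimethylsilyloxy)-3,5-dimethoxyphenyl]-2-{2-hydroxy-4-[(E)-3-hydroxyprop-1-enyl]-6-methoxyphenoxy}propan-1-ol | OC[C@H](Oc1c(O)cc(/C=C/CO)cc1OC)Cc1cc(OC)c(O[Si](C)(C)C(C)(C)C)c(OC)c1
F11 | step 8 | 4-[(2R)-3-hydroxy-2-{2-hydroxy-4-[(E)-3-hydroxyprop-1-enyl]-6-methoxyphenoxy}propyl]-2,6-dimethoxyphenol | OC[C@H](Oc1c(O)cc(/C=C/CO)cc1OC)Cc1cc(OC)c(O)c(OC)c1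
A1 | alternative 1 | methyl (2S,3R)-3-[4-(tert-butyldimethylsilyloxy)-3,5-dimethoxyphenyl]-2,3-dihydroxypropanoate | COC(=O)[C@@H](O)[C@H](O)c1cc(OC)c(O[Si](C)(C)C(C)(C)C)c(OC)c1
A2 | alternative 1 | methyl (2R,3R)-3-[4-(tert-butyldimethylsilyloxy)-3,5-dimethoxyphenyl]-3-hydroxy-2-{2-hydroxy-6-methoxy-4-[(E)-3-methoxy-3-oxoprop-1-enyl]phenoxy}propanoate | COC(=O)[C@H](Oc1c(O)cc(/C=C/C(=O)OC)cc1OC)[C@H](O)c1cc(OC)c(O[Si](C)(C)C(C)(C)C)c(OC)c1
A3 | alternative 2 | 4-[(E)-3-hydroxyprop-1-enyl]-2,6-dimethoxyphenol (sinapyl alcohol) | COc1cc(/C=C/CO)cc(OC)c1O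
A4 | alternative 2 | 5-[(E)-3-hydroxyprop-1-enyl]-3-methoxybenzene-1,2-diol (5-hydroxyconiferyl alcohol) | COc1cc(/C=C/CO)cc(O)c1O
A5 | alternative 2 | 4-[(2R,3R)-3-(hydroxymethyl)-7-[(E)-3-hydroxyprop-1-enyl]-5-methoxy-2,3-dihydro-1,4-benzodioxin-2-yl]-2,6-dimethoxyphenol | COc1cc([C@H]2Oc3cc(/C=C/CO)cc(OC)c3O[C@@H]2CO)cc(OC)c1O
A6 | alternative 3 | methyl 2-{2-bromo-6-methoxy-4-[(E)-3-methoxy-3-oxoprop-1-enyl]phenoxy}-3-[3,5-dimethoxy-4-(pivaloyloxy)phenyl]-3-oxopropanoate (racemic) | COC(=O)C(Oc1c(Br)cc(/C=C/C(=O)OC)cc1OC)C(=O)c1cc(OC)c(OC(=O)C(C)(C)C)c(OC)c1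
A7 | alternative 3 | methyl (2R,3S)-2-{2-bromo-6-methoxy-4-[(E)-3-methoxy-3-oxoprop-1-enyl]phenoxy}-3-[3,5-dimethoxy-4-(pivaloyloxy)phenyl]-3-hydroxypropanoate | COC(=O)[C@H](Oc1c(Br)cc(/C=C/C(=O)OC)cc1OC)[C@@H](O)c1cc(OC)c(OC(=O)C(C)(C)C)c(OC)c1
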